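## Retrosynthetic overview
1. Disconnect the phenol acetate, the C4 aryl ester and the epoxide, which comes from the Δ6 alkene.
2. The C3 tertiary carbinol (isopropyl plus OH) comes from adding iPrMgCl to a trans-fused hydroazulenone.
3. The seven-membered ring is closed last by RCM between an allyl group on the quaternary carbon and a methallyl carbinol on C3a. This forms the trisubstituted Δ6 alkene.
4. The cyclopentanone carries the quaternary methyl stereocenter and the adjacent aldol carbinol. Both come from a Cu-catalysed asymmetric conjugate addition of MeMgBr to 3-allylcyclopentenone, with the enolate trapped in situ by 3-methylbut-3-enal.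
5. Ring order: the five-membered ring is already present as the enone, and the seven-membered ring is formed by RCM.

**Assumption:** the target's absolute configuration is as drawn in the given SMILES. The ACA ligand enantiomer is chosen to give the 8aR quaternary centre.

## Route

**Step 1**
Reactants: 1 (3-ethoxycyclopent-2-en-1-one), 2 (allylmagnesium bromide)
Product: 3 (3-allylcyclopent-2-en-1-one)
Conditions: 2 (1.2 equiv), THF, −78 → 0 °C; then 2 M HCl, THF, 0 °C
Reagents that add atoms: allylmagnesium bromide C=CC[Mg]Br; water O
Why: Grignard 1,2-addition to the vinylogous ester, then acid elimination and hydrolysis (Stork–Danheiser-type transposition) gives the 3-substituted enone; there are no stereocenters.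

**Step 2**
Reactants: 4 (3-methylbut-3-en-1-ol)
Product: 5 (3-methylbut-3-enal)
Conditions: Dess–Martin periodinane, NaHCO3, CH2Cl2, 0 °C; use the crude solution immediately
Reagents that add atoms: none
Why: Dess–Martin oxidation gives the β,γ-unsaturated aldehyde under mild, non-isomerising conditions.

**Step 3**
Reactants: 3 (3-allylcyclopent-2-en-1-one), 6 (methylmagnesium bromide), 5 (3-methylbut-3-enal)
Product: 7, (2S,3R)-2-[(1S)-1-hydroxy-3-methylbut-3-en-1-yl]-3-methyl-3-(prop-2-en-1-yl)cyclopentan-1-one
Conditions: 6 (1.1 equiv), CuBr·SMe2 (5 mol %), chiral ferrocenyl diphosphine (Josiphos type, 6 mol %), MTBE, −78 °C; then 5 (1.5 equiv), −78 → −40 °C; sat. NH4Cl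
Reagents that add atoms: methylmagnesium bromide C[Mg]Br (the aldehyde is numbered reactant 5)
Why: Cu-catalysed asymmetric conjugate addition (ACA) sets the quaternary C3 (R) and generates the magnesium enolate regiospecifically at C2. That enolate undergoes a Zimmerman–Traxler aldol; the ring-locked E-enolate gives the anti aldol, and the aldehyde approaches anti to the allyl group (cis to methyl), giving the trans relationship to allyl needed for the trans ring fusion.

**Step 4**
Reactants: 7
Product: 8, (3aS,4S,8aR)-4-hydroxy-6,8a-dimethyl-2,3a,4,5,8,8a-hexahydroazulen-3(1H)-one (trans-fused)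
Conditions: Hoveyda–Grubbs II (10 mol %), DCE (5 mM), 60 °C, Ar sparge
Reagents that add atoms: none (ethylene is lost)
Why: ring-closing metathesis (RCM) joins the allyl CH=CH2 and the methallyl C(Me)=CH2 to give the trisubstituted Δ6 cycloheptene; no stereocenter is created or altered, and the trans tethers (Cg up, allyl down) give the trans-fused ring.

**Step 5**
Reactants: 8, 9 (isopropylmagnesium chloride)
Product: 10, (3R,3aS,4S,8aR)-6,8a-dimethyl-3-(propan-2-yl)-1,2,3,3a,4,5,8,8a-octahydroazulene-3,4-diol
Conditions: 9·LiCl (4 equiv), CeCl3 (3 equiv), THF, −78 → 0 °C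
Reagents that add atoms: isopropylmagnesium chloride CC(C)[Mg]Cl
Why: organocerium-moderated Grignard addition suppresses enolisation and reduction, and the C4 magnesium alkoxide (one equivalent of 9 deprotonates the C4–OH) directs delivery. The isopropyl group adds to the face anti to the C3a side chain and the axial angular methyl, setting the C3 carbinol (R) with OH cis to C4.

**Step 6**
Reactants: 10, 11 (4-acetoxybenzoyl chloride)
Product: 12, the C4 4-acetoxybenzoate of the diol
Conditions: 11 (1.5 equiv), DMAP (0.2 equiv), Et3N, CH2Cl2, 0 °C → rt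
Reagents that add atoms: 4-acetoxybenzoyl chloride CC(=O)Oc1ccc(cc1)C(Cl)=O
Why: DMAP-catalysed acylation (Steglich-type) is selective for the secondary C4–OH over the hindered tertiary C3–OH, and the configuration at C4 is retained.

**Step 7**
Reactants: 12, 13 (mCPBA)
Product: 14, the 6,7-epoxide of 12
Conditions: 13 (1.2 equiv), NaHCO3, CH2Cl2, 0 °C
Reagents that add atoms: mCPBA OOC(=O)c1cccc(Cl)c1
Why: Prilezhaev epoxidation occurs only at the one alkene, and the peracid attacks the face anti to the axial angular methyl, giving the (6R,7S) epoxide cis to the C4 ester.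

**Step 8**
Reactants: 14
Product: 15, the target
Conditions: K2CO3 (0.3 equiv), MeOH, 0 °C, 20 min
Reagents that add atoms: none
Why: methanolysis of the labile phenolic acetate is far faster than cleavage of the hindered alkyl benzoate or opening of the trisubstituted epoxide, and the resulting phenoxide further protects the ester.

## Compound list
1 | 3-ethoxycyclopent-2-en-1-one | CCOC1=CC(=O)CC1 | starting material
2 | allylmagnesium bromide | C=CC[Mg]Br | starting material
3 | 3-allylcyclopent-2-en-1-one | C=CCC1=CC(=O)CC1 | intermediate
4 | 3-methylbut-3-en-1-ol | C=C(C)CCO | starting material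
5 | 3-methylbut-3-enal | C=C(C)CC=O | intermediate
6 | methylmagnesium bromide | C[Mg]Br | starting material
7 | (2S,3R)-2-[(1S)-1-hydroxy-3-methylbut-3-en-1-yl]-3-methyl-3-allylcyclopentan-1-one | C=CC[C@@]1(C)CCC(=O)[C@@H]1[C@@H](O)CC(C)=C | intermediate
8 | (3aS,4S,8aR)-4-hydroxy-6,8a-dimethyl-hexahydroazulen-3-one | C[C@]12CCC(=O)[C@@H]1[C@@H](O)CC(C)=CC2 | intermediate
9 | isopropylmagnesium chloride | CC(C)[Mg]Cl | starting material
10 | (3R,3aS,4S,8aR)-6,8a-dimethyl-3-(propan-2-yl)-1,2,3,3a,4,5,8,8a-octahydroazulene-3,4-diol | CC(C)[C@]1(O)CC[C@]2(C)CC=C(C)C[C@H](O)[C@H]21 | intermediate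
11 | 4-acetoxybenzoyl chloride | CC(=O)Oc1ccc(cc1)C(Cl)=O | starting material
12 | 4-(4-acetoxybenzoate) of 10 | CC(C)[C@]1(O)CC[C@]2(C)CC=C(C)C[C@H](OC(=O)c3ccc(OC(C)=O)cc3)[C@H]21 | intermediate
13 | mCPBA | OOC(=O)c1cccc(Cl)c1 | starting material
14 | 6,7-epoxy-12 (acetate) | CC(C)[C@]1(O)CC[C@]2(C)C[C@@H]3O[C@]3(C)C[C@H](OC(=O)c3ccc(OC(C)=O)cc3)[C@H]21 | intermediate
15 | (3R,3aS,4S,6R,7S,8aR)-6,7-epoxy-3-hydroxy-6,8a-dimethyl-3-isopropyl-decahydroazulen-4-yl 4-hydroxybenzoate | CC(C)[C@]1(O)CC[C@]2(C)C[C@@H]3O[C@]3(C)C[C@H](OC(=O)c3ccc(O)cc3)[C@H]21 | target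

## Totals
Total steps: 8. Longest linear sequence: 7 (1 → 3 → 7 → 8 → 10 → 12 → 14 → 15).

## Three steps most likely to fail
1. **Step 3 (ACA–aldol).** Risks are the ee at the allyl/methyl quaternary centre, γ-deprotonation of the allyl enone, enolisation of the β,γ-unsaturated aldehyde, and the Ch/Cg diastereoselectivity.
   Fallback: trap the ACA enolate as its TMS enol ether, then run a Ti-mediated Mukaiyama aldol with 5, so that a less basic nucleophile is used.
2. **Step 4 (RCM).** A trisubstituted alkene must form in a trans-fused, quaternary-congested cycloheptene.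
   Fallback: close the ring by intramolecular Nozaki–Hiyama–Kishi allylation, with a γ-selective allylchromium from a Cq-tethered allylic bromide adding to a C3a-aldehyde. This forms Cf–Cg, sets the Δ6 alkene and sets the carbinol.
3. **Step 5 (iPr addition).** The hindered, enolisable β-hydroxyketone may give reduction or enolisation, or the wrong face.
   Fallback: add isopropenyllithium/CeCl3, then do a hydroxyl-directed hydrogenation (Crabtree) of the isopropenyl group, so that the carbinol is built with an sp2 nucleophile.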